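## Retrosynthetic overview

1. The C4 diol comes from water opening a C4 spiro-epoxide at its CH2 end; the epoxide comes from a Sharpless epoxidation of a macrocyclic 2-methylidene-3-ol, and C3 is oxidised only then.
2. The only ring closure in the skeleton is the 14-membered lactone, formed by Shiina macrolactonisation (C13–O to C1) of a C1–C13 seco acid; the oxirane is made and opened afterwards.
3. The seco acid comes from a Stille allyl–vinyl coupling (C5–C6) of a C6–C13 alkenylstannane with a C1–C5 allylic chloride.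
4. The C1–C5 piece: Evans magnesium anti-aldol (sets C2, and C3 as a temporary control centre). The C6–C13 piece: Evans alkylation (C8), alkyne homologation and hydrostannation (E-C6=C7), and Stille diene synthesis (C10–C11) with a C11–C13 carbinol from catalytic Et2Zn addition (C13).
5. Three branches of 4, 7 and 6 steps converge; 7 steps follow the union.

Assumption: the SMILES is read as 2R,4R,8S,13S with 6E and 11E, in the chain numbering C1 (lactone C=O) to C13 (carbinol carbon carrying the ethyl group) used below.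

## Route

Step 1
Reactants: 1 prop-2-yn-1-ol
Product: 3 (E)-3-iodo-2-methylprop-2-en-1-ol, via alkenylalane 2 (not isolated)
Conditions: Me3Al (3 equiv), Cp2ZrCl2 (0.25 equiv), CH2Cl2, 0 °C to rt; then I2, THF, −30 to 0 °C; aqueous work-up
Reagents that add atoms: trimethylaluminium C[Al](C)C; iodine II
Why: Negishi zirconium-catalysed carboalumination adds methyl and aluminium syn across the alkyne with methyl on the internal carbon, and iodinolysis of the C–Al bond with retention gives only the E iodide.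

Step 2
Reactants: 3 (E)-3-iodo-2-methylprop-2-en-1-ol
Product: 4 (E)-3-iodo-2-methylprop-2-enal
Conditions: MnO2 (10 equiv), CH2Cl2, rt
Reagents that add atoms: none
Why: Allylic oxidation with MnO2 stops at the aldehyde and leaves the alkene geometry and the C–I bond untouched.

Step 3
Reactants: 4 (E)-3-iodo-2-methylprop-2-enal
Product: 5 (3S,1E)-1-iodo-2-methylpent-1-en-3-ol
Conditions: Et2Zn (2.5 equiv), (2S)-(−)-3-exo-morpholinoisoborneol (4 mol %), toluene/hexane, 0 °C; aqueous work-up
Reagents that add atoms: diethylzinc CC[Zn]CC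
Why: Amino-alcohol-catalysed enantioselective diethylzinc addition, in which this ligand delivers ethyl to the aldehyde face that gives the S carbinol (the alkenyl group taking the place of phenyl in the benzaldehyde model), sets C13.

Step 4
Reactants: 5 (3S,1E)-1-iodo-2-methylpent-1-en-3-ol
Product: 7 (3S,1E)-2-methyl-1-(tributylstannyl)pent-1-en-3-ol, via dilithio species 6 (not isolated)
Conditions: t-BuLi (3.1 equiv), Et2O, −78 °C; then Bu3SnCl (1.1 equiv), −78 °C to rt
Reagents that add atoms: tributyltin chloride CCCC[Sn](Cl)(CCCC)CCCC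
Why: After O-deprotonation, iodine–lithium exchange proceeds with retention of the E geometry and the alkenyllithium is stannylated, giving the nucleophilic Stille partner without touching C13.

Step 5
Reactants: 8 (R)-4-benzyl-3-propionyloxazolidin-2-one; 9 2,3-dibromoprop-1-ene
Product: 11 (R)-4-benzyl-3-[(S)-4-bromo-2-methylpent-4-enoyl]oxazolidin-2-one, via sodium enolate 10 (not isolated)
Conditions: NaHMDS (1.1 equiv), THF, −78 °C; then 9 (3 equiv), −78 to −45 °C
Reagents that add atoms: none
Why: Evans asymmetric alkylation, in which the chelated Z sodium enolate is allylated on the face opposite the benzyl group, sets C8 as S (dr > 95:5), and only the allylic bromide of 9 reacts.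

Step 6
Reactants: 11 (R)-4-benzyl-3-[(S)-4-bromo-2-methylpent-4-enoyl]oxazolidin-2-one
Product: 12 (S)-4-bromo-2-methylpent-4-en-1-ol
Conditions: LiBH4 (1.5 equiv), MeOH (1.5 equiv), Et2O, 0 °C
Reagents that add atoms: none
Why: Reductive cleavage of the imide releases the primary alcohol and the recoverable auxiliary without epimerising C8 or reducing the vinyl bromide.

Step 7
Reactants: 12 (S)-4-bromo-2-methylpent-4-en-1-ol
Product: 13 (S)-4-bromo-2-methylpent-4-enal
Conditions: Dess–Martin periodinane (1.2 equiv), NaHCO3, CH2Cl2, 0 °C to rt; used crude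
Reagents that add atoms: none
Why: Buffered Dess–Martin oxidation gives the α-branched aldehyde under non-enolising conditions, so C8 is kept.

Step 8
Reactants: 13 (S)-4-bromo-2-methylpent-4-enal
Product: 14 (S)-5-bromo-3-methylhex-5-en-1-yne
Conditions: dimethyl (1-diazo-2-oxopropyl)phosphonate (1.3 equiv), K2CO3 (2 equiv), MeOH, 0 °C to rt
Reagents that add atoms: dimethyl (1-diazo-2-oxopropyl)phosphonate COP(=O)(OC)C(=[N+]=[N-])C(C)=O
Why: Seyferth–Gilbert homologation in the Ohira–Bestmann variant converts the aldehyde into the terminal alkyne through an alkylidene carbene, under conditions mild enough to leave the α-stereocenter intact.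

Step 9
Reactants: 14 (S)-5-bromo-3-methylhex-5-en-1-yne
Product: 16 (S)-6-bromo-4-methylhept-6-en-2-yne, via lithium acetylide 15 (not isolated)
Conditions: LDA (1.05 equiv), THF, −78 °C; then MeI (3 equiv), DMPU, −78 °C to rt
Reagents that add atoms: iodomethane CI
Why: Acetylide alkylation installs the carbon that becomes the C6 methyl, and the amide base avoids bromine–lithium exchange at the vinyl bromide.

Step 10
Reactants: 16 (S)-6-bromo-4-methylhept-6-en-2-yne; 7 (3S,1E)-2-methyl-1-(tributylstannyl)pent-1-en-3-ol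
Product: 17 (3S,4E,8S)-4,8-dimethyl-6-methylideneundec-4-en-9-yn-3-ol
Conditions: Pd(PPh3)4 (5 mol %), CuI (10 mol %), CsF (2 equiv), DMF, 45 °C
Reagents that add atoms: none
Why: Stille coupling of the 2-bromoalkene with the E alkenylstannane (zerovalent palladium, copper co-catalysis, fluoride activation) forms the C10–C11 bond with retention and gives the 2-substituted diene, while the internal alkyne and the free hydroxyl are tolerated.

Step 11
Reactants: 17 (3S,4E,8S)-4,8-dimethyl-6-methylideneundec-4-en-9-yn-3-ol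
Product: 18 (3S,4E,8S,9E)-4,8-dimethyl-6-methylidene-10-(tributylstannyl)undeca-4,9-dien-3-ol
Conditions: Bu3SnH (1.3 equiv), PdCl2(PPh3)2 (3 mol %), THF, 0 °C
Reagents that add atoms: tributyltin hydride CCCC[SnH](CCCC)CCCC
Why: Palladium-catalysed hydrostannation adds H and Sn syn across the alkyne with tin on the methyl-bearing carbon remote from the branched C8, giving the E trisubstituted alkenylstannane (C6=C7) much faster than any addition to the hindered diene.

Step 12
Reactants: 19 2-methylidenepropane-1,3-diol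
Product: 20 2-{[(4-methoxybenzyl)oxy]methyl}prop-2-en-1-ol
Conditions: NaH (1.0 equiv), THF, 0 °C; then 4-methoxybenzyl chloride (1.0 equiv), Bu4NI (5 mol %), rt
Reagents that add atoms: 4-methoxybenzyl chloride COc1ccc(CCl)cc1
Why: Williamson monoetherification of the symmetric diol through its monosodium salt differentiates the two hydroxymethyl arms.

Step 13
Reactants: 20 2-{[(4-methoxybenzyl)oxy]methyl}prop-2-en-1-ol
Product: 21 2-{[(4-methoxybenzyl)oxy]methyl}prop-2-enal
Conditions: MnO2 (15 equiv), CH2Cl2, rt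
Reagents that add atoms: none
Why: Allylic oxidation with MnO2 gives the non-enolisable 2-substituted acrolein without touching the benzylic ether.

Step 14
Reactants: 22 (S)-4-benzyl-3-propionyloxazolidin-2-one; 21 2-{[(4-methoxybenzyl)oxy]methyl}prop-2-enal
Product: 24 (S)-4-benzyl-3-[(2R,3S)-3-hydroxy-4-{[(4-methoxybenzyl)oxy]methyl}-2-methylpent-4-enoyl]oxazolidin-2-one, via silyl ether 23 (not isolated)
Conditions: MgCl2 (0.2 equiv), Et3N (2 equiv), Me3SiCl (1.5 equiv), EtOAc, rt; then 1 M HCl, THF, rt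
Reagents that add atoms: none
Why: In the Evans magnesium-halide-catalysed anti-aldol the chelated Z magnesium enolate adds to the enal on the face opposite the benzyl group (the alkylation face) through a boat transition state, setting C2 as R and C3 as S (anti), with the aldolate trapped as its silyl ether and desilylated on work-up.

Step 15
Reactants: 24 (S)-4-benzyl-3-[(2R,3S)-3-hydroxy-4-{[(4-methoxybenzyl)oxy]methyl}-2-methylpent-4-enoyl]oxazolidin-2-one
Product: 25 (S)-4-benzyl-3-[(2R,3S)-4-{[(4-methoxybenzyl)oxy]methyl}-2-methyl-3-(triethylsilyloxy)pent-4-enoyl]oxazolidin-2-one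
Conditions: Et3SiOTf (1.2 equiv), 2,6-lutidine (2 equiv), CH2Cl2, −78 °C
Reagents that add atoms: triethylsilyl trifluoromethanesulfonate CC[Si](CC)(CC)OS(=O)(=O)C(F)(F)F
Why: Silylation masks the C3 hydroxyl so that it cannot compete as a nucleophile in the later lactonisation, while remaining removable under mild fluoride conditions.

Step 16
Reactants: 25 (S)-4-benzyl-3-[(2R,3S)-4-{[(4-methoxybenzyl)oxy]methyl}-2-methyl-3-(triethylsilyloxy)pent-4-enoyl]oxazolidin-2-one
Product: 26 (S)-4-benzyl-3-[(2R,3S)-4-(hydroxymethyl)-2-methyl-3-(triethylsilyloxy)pent-4-enoyl]oxazolidin-2-one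
Conditions: DDQ (1.3 equiv), CH2Cl2/pH 7 buffer (10:1), 0 °C to rt
Reagents that add atoms: none
Why: Oxidative cleavage of the 4-methoxybenzyl ether with DDQ frees the primary allylic alcohol while the silyl ether, imide and isolated 1,1-disubstituted alkene are inert (no diene is present yet).

Step 17
Reactants: 26 (S)-4-benzyl-3-[(2R,3S)-4-(hydroxymethyl)-2-methyl-3-(triethylsilyloxy)pent-4-enoyl]oxazolidin-2-one
Product: 28 (S)-4-benzyl-3-[(2R,3S)-4-(chloromethyl)-2-methyl-3-(triethylsilyloxy)pent-4-enoyl]oxazolidin-2-one, via allylic mesylate 27 (not isolated)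
Conditions: MsCl (1.3 equiv), 2,4,6-collidine (2 equiv), LiCl (3 equiv), DMF, 0 °C
Reagents that add atoms: lithium chloride [Li+].[Cl-]
Why: Collington–Meyers chlorination (mesylation then chloride displacement in the same flask) gives the allylic chloride without allylic transposition problems, because both allyl termini are CH2.

Step 18
Reactants: 18 (3S,4E,8S,9E)-4,8-dimethyl-6-methylidene-10-(tributylstannyl)undeca-4,9-dien-3-ol; 28 (S)-4-benzyl-3-[(2R,3S)-4-(chloromethyl)-2-methyl-3-(triethylsilyloxy)pent-4-enoyl]oxazolidin-2-one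
Product: 29 (S)-4-benzyl-3-[(2R,3S,6E,8S,11E,13S)-13-hydroxy-2,6,8,12-tetramethyl-4,10-dimethylidene-3-(triethylsilyloxy)pentadeca-6,11-dienoyl]oxazolidin-2-one
Conditions: Pd2(dba)3 (5 mol %), P(2-furyl)3 (20 mol %), CuI (20 mol %), NMP, 40 °C
Reagents that add atoms: none
Why: Stille allyl–vinyl coupling joins C5 to C6 under neutral conditions; the allyl–palladium intermediate has two equivalent CH2 termini (no regiochemical issue) and the alkenyl group is transferred with retention, fixing E-C6=C7.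

Step 19
Reactants: 29 (S)-4-benzyl-3-[(2R,3S,6E,8S,11E,13S)-13-hydroxy-2,6,8,12-tetramethyl-4,10-dimethylidene-3-(triethylsilyloxy)pentadeca-6,11-dienoyl]oxazolidin-2-one
Product: 31 (2R,3S,6E,8S,11E,13S)-13-hydroxy-2,6,8,12-tetramethyl-4,10-dimethylidene-3-(triethylsilyloxy)pentadeca-6,11-dienoic acid, via peroxy acid salt 30 (not isolated)
Conditions: LiOH (2 equiv), H2O2 (4 equiv), THF/H2O (3:1), 0 °C; then Na2SO3; then 1 M HCl to pH 4 at 0 °C
Reagents that add atoms: hydrogen peroxide OO
Why: Hydroperoxide attacks the exocyclic imide carbonyl selectively (Evans auxiliary cleavage) and sulfite reduces the peracid, giving the seco acid without epimerising C2.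

Step 20
Reactants: 31 (2R,3S,6E,8S,11E,13S)-13-hydroxy-2,6,8,12-tetramethyl-4,10-dimethylidene-3-(triethylsilyloxy)pentadeca-6,11-dienoic acid
Product: 33 (3R,4S,7E,9S,12E,14S)-14-ethyl-3,7,9,13-tetramethyl-5,11-dimethylidene-4-(triethylsilyloxy)oxacyclotetradeca-7,12-dien-2-one, via mixed anhydride 32 (not isolated)
Conditions: 2-methyl-6-nitrobenzoic anhydride (1.3 equiv), DMAP (3 equiv), CH2Cl2, rt, syringe-pump addition over 12 h to 1 mM
Reagents that add atoms: none
Why: Shiina macrolactonisation activates the acid as a mixed anhydride and, at high dilution, the only free hydroxyl (C13) closes the 14-membered ring, which is the key ring-forming step.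

Step 21
Reactants: 33 (3R,4S,7E,9S,12E,14S)-14-ethyl-3,7,9,13-tetramethyl-5,11-dimethylidene-4-(triethylsilyloxy)oxacyclotetradeca-7,12-dien-2-one
Product: 34 (3R,4S,7E,9S,12E,14S)-14-ethyl-4-hydroxy-3,7,9,13-tetramethyl-5,11-dimethylideneoxacyclotetradeca-7,12-dien-2-one
Conditions: HF·pyridine, pyridine, THF, 0 °C
Reagents that add atoms: none
Why: Buffered fluoride desilylation frees the C3 hydroxyl, now the only allylic alcohol in the molecule, without affecting the lactone or the alkenes.

Step 22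
Reactants: 34 (3R,4S,7E,9S,12E,14S)-14-ethyl-4-hydroxy-3,7,9,13-tetramethyl-5,11-dimethylideneoxacyclotetradeca-7,12-dien-2-one
Product: 35 (3R,4S,5R,7E,9S,12E,14S)-14-ethyl-4-hydroxy-3,7,9,13-tetramethyl-11-methylidenespiro[oxacyclotetradeca-7,12-diene-5,2'-oxiran]-2-one
Conditions: Ti(OiPr)4 (0.5 equiv), L-(+)-diisopropyl tartrate (0.6 equiv), t-BuOOH (2 equiv, in isooctane), 4 Å molecular sieves, CH2Cl2, −20 °C
Reagents that add atoms: tert-butyl hydroperoxide CC(C)(C)OO
Why: In this Sharpless asymmetric epoxidation the 3S carbinol is the fast-reacting (matched) enantiomer for L-(+)-tartrate, so oxygen is delivered to the face that gives the erythro epoxide with C4 as R (the same facial sense that makes (S)-glycidol from allyl alcohol), and the other alkenes carry no free allylic hydroxyl.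

Step 23
Reactants: 35 (3R,4S,5R,7E,9S,12E,14S)-14-ethyl-4-hydroxy-3,7,9,13-tetramethyl-11-methylidenespiro[oxacyclotetradeca-7,12-diene-5,2'-oxiran]-2-one
Product: 36 (3R,5R,7E,9S,12E,14S)-14-ethyl-3,7,9,13-tetramethyl-11-methylidenespiro[oxacyclotetradeca-7,12-diene-5,2'-oxirane]-2,4-dione
Conditions: Dess–Martin periodinane (1.5 equiv), NaHCO3, CH2Cl2, 0 °C
Reagents that add atoms: none
Why: Buffered Dess–Martin oxidation unveils the C3 ketone (and thus the β-keto lactone) late and under non-basic conditions, so the C2 configuration set in step 14 is kept and the control centre at C3 is erased.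

Step 24
Reactants: 36 (3R,5R,7E,9S,12E,14S)-14-ethyl-3,7,9,13-tetramethyl-11-methylidenespiro[oxacyclotetradeca-7,12-diene-5,2'-oxirane]-2,4-dione
Product: 37 (3R,5R,7E,9S,12E,14S)-14-ethyl-5-hydroxy-5-(hydroxymethyl)-3,7,9,13-tetramethyl-11-methylideneoxacyclotetradeca-7,12-diene-2,4-dione (CNP0240796.6)
Conditions: HClO4 (0.05 M, 0.2 equiv), THF/H2O (3:1), 0 °C to rt
Reagents that add atoms: water O
Why: Acid-catalysed epoxide hydrolysis is directed to the unhindered CH2 terminus because the adjacent ketone prevents ionisation at C4, so the C4–O bond and the R configuration are retained and the tertiary and primary hydroxyls appear together.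

## Compound list

1 | prop-2-yn-1-ol | C#CCO | starting material
2 | (E)-alkenylalane: dimethyl[3-(dimethylalumanyloxy)-2-methylprop-1-en-1-yl]alumane | C[Al](C)OC/C(C)=C/[Al](C)C | intermediate (not isolated)
3 | (E)-3-iodo-2-methylprop-2-en-1-ol | OC/C(C)=C/I | intermediate
4 | (E)-3-iodo-2-methylprop-2-enal | O=C/C(C)=C/I | intermediate
5 | (3S,1E)-1-iodo-2-methylpent-1-en-3-ol | CC[C@H](O)/C(C)=C/I | intermediate
6 | lithium (3S,1E)-1-lithio-2-methylpent-1-en-3-olate | CC[C@H](O[Li])/C(C)=C/[Li] | intermediate (not isolated)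
7 | (3S,1E)-2-methyl-1-(tributylstannyl)pent-1-en-3-ol | CC[C@H](O)/C(C)=C/[Sn](CCCC)(CCCC)CCCC | intermediate
8 | (R)-4-benzyl-3-propionyloxazolidin-2-one | CCC(=O)N1[C@H](Cc2ccccc2)COC1=O | starting material
9 | 2,3-dibromoprop-1-ene | C=C(Br)CBr | starting material
10 | sodium (Z)-enolate of 8 | C/C=C(\[O-])N1[C@H](Cc2ccccc2)COC1=O.[Na+] | intermediate (not isolated)
11 | (R)-4-benzyl-3-[(S)-4-bromo-2-methylpent-4-enoyl]oxazolidin-2-one | C=C(Br)C[C@H](C)C(=O)N1[C@H](Cc2ccccc2)COC1=O | intermediate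
12 | (S)-4-bromo-2-methylpent-4-en-1-ol | C=C(Br)C[C@H](C)CO | intermediate
13 | (S)-4-bromo-2-methylpent-4-enal | C=C(Br)C[C@H](C)C=O | intermediate
14 | (S)-5-bromo-3-methylhex-5-en-1-yne | C=C(Br)C[C@H](C)C#C | intermediate
15 | lithium acetylide of 14 | C=C(Br)C[C@H](C)C#C[Li] | intermediate (not isolated)
16 | (S)-6-bromo-4-methylhept-6-en-2-yne | C=C(Br)C[C@H](C)C#CC | intermediate
17 | (3S,4E,8S)-4,8-dimethyl-6-methylideneundec-4-en-9-yn-3-ol | CC#C[C@@H](C)CC(=C)/C=C(\C)[C@@H](O)CC | intermediate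
18 | (3S,4E,8S,9E)-4,8-dimethyl-6-methylidene-10-(tributylstannyl)undeca-4,9-dien-3-ol | CCCC[Sn](CCCC)(CCCC)/C(C)=C/[C@@H](C)CC(=C)/C=C(\C)[C@@H](O)CC | intermediate
19 | 2-methylidenepropane-1,3-diol | C=C(CO)CO | starting material
20 | 2-{[(4-methoxybenzyl)oxy]methyl}prop-2-en-1-ol | C=C(CO)COCc1ccc(OC)cc1 | intermediate
21 | 2-{[(4-methoxybenzyl)oxy]methyl}prop-2-enal | C=C(C=O)COCc1ccc(OC)cc1 | intermediate
22 | (S)-4-benzyl-3-propionyloxazolidin-2-one | CCC(=O)N1[C@@H](Cc2ccccc2)COC1=O | starting material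
23 | 3-O-trimethylsilyl ether of 24 | C=C(COCc1ccc(OC)cc1)[C@@H](O[Si](C)(C)C)[C@@H](C)C(=O)N1[C@@H](Cc2ccccc2)COC1=O | intermediate (not isolated)
24 | (S)-4-benzyl-3-[(2R,3S)-3-hydroxy-4-{[(4-methoxybenzyl)oxy]methyl}-2-methylpent-4-enoyl]oxazolidin-2-one | C=C(COCc1ccc(OC)cc1)[C@@H](O)[C@@H](C)C(=O)N1[C@@H](Cc2ccccc2)COC1=O | intermediate
25 | (S)-4-benzyl-3-[(2R,3S)-4-{[(4-methoxybenzyl)oxy]methyl}-2-methyl-3-(triethylsilyloxy)pent-4-enoyl]oxazolidin-2-one | C=C(COCc1ccc(OC)cc1)[C@@H](O[Si](CC)(CC)CC)[C@@H](C)C(=O)N1[C@@H](Cc2ccccc2)COC1=O | intermediate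
26 | (S)-4-benzyl-3-[(2R,3S)-4-(hydroxymethyl)-2-methyl-3-(triethylsilyloxy)pent-4-enoyl]oxazolidin-2-one | C=C(CO)[C@@H](O[Si](CC)(CC)CC)[C@@H](C)C(=O)N1[C@@H](Cc2ccccc2)COC1=O | intermediate
27 | allylic methanesulfonate of 26 | C=C(COS(C)(=O)=O)[C@@H](O[Si](CC)(CC)CC)[C@@H](C)C(=O)N1[C@@H](Cc2ccccc2)COC1=O | intermediate (not isolated)
28 | (S)-4-benzyl-3-[(2R,3S)-4-(chloromethyl)-2-methyl-3-(triethylsilyloxy)pent-4-enoyl]oxazolidin-2-one | C=C(CCl)[C@@H](O[Si](CC)(CC)CC)[C@@H](C)C(=O)N1[C@@H](Cc2ccccc2)COC1=O | intermediate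
29 | (S)-4-benzyl-3-[(2R,3S,6E,8S,11E,13S)-13-hydroxy-2,6,8,12-tetramethyl-4,10-dimethylidene-3-(triethylsilyloxy)pentadeca-6,11-dienoyl]oxazolidin-2-one | CC[C@H](O)/C(C)=C/C(=C)C[C@H](C)/C=C(\C)CC(=C)[C@@H](O[Si](CC)(CC)CC)[C@@H](C)C(=O)N1[C@@H](Cc2ccccc2)COC1=O | intermediate
30 | lithium peroxycarboxylate corresponding to 31 | CC[C@H](O)/C(C)=C/C(=C)C[C@H](C)/C=C(\C)CC(=C)[C@@H](O[Si](CC)(CC)CC)[C@@H](C)C(=O)O[O-].[Li+] | intermediate (not isolated)
31 | (2R,3S,6E,8S,11E,13S)-13-hydroxy-2,6,8,12-tetramethyl-4,10-dimethylidene-3-(triethylsilyloxy)pentadeca-6,11-dienoic acid | CC[C@H](O)/C(C)=C/C(=C)C[C@H](C)/C=C(\C)CC(=C)[C@@H](O[Si](CC)(CC)CC)[C@@H](C)C(=O)O | intermediate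
32 | mixed anhydride of 31 with 2-methyl-6-nitrobenzoic acid | CC[C@H](O)/C(C)=C/C(=C)C[C@H](C)/C=C(\C)CC(=C)[C@@H](O[Si](CC)(CC)CC)[C@@H](C)C(=O)OC(=O)c1c(C)cccc1[N+](=O)[O-] | intermediate (not isolated)
33 | (3R,4S,7E,9S,12E,14S)-14-ethyl-3,7,9,13-tetramethyl-5,11-dimethylidene-4-(triethylsilyloxy)oxacyclotetradeca-7,12-dien-2-one | C=C1/C=C(\C)[C@H](CC)OC(=O)[C@H](C)[C@H](O[Si](CC)(CC)CC)C(=C)C/C(C)=C/[C@@H](C)C1 | intermediate
34 | (3R,4S,7E,9S,12E,14S)-14-ethyl-4-hydroxy-3,7,9,13-tetramethyl-5,11-dimethylideneoxacyclotetradeca-7,12-dien-2-one | C=C1/C=C(\C)[C@H](CC)OC(=O)[C@H](C)[C@H](O)C(=C)C/C(C)=C/[C@@H](C)C1 | intermediate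
35 | (3R,4S,5R,7E,9S,12E,14S)-14-ethyl-4-hydroxy-3,7,9,13-tetramethyl-11-methylidenespiro[oxacyclotetradeca-7,12-diene-5,2'-oxiran]-2-one | C=C1/C=C(\C)[C@H](CC)OC(=O)[C@H](C)[C@H](O)[C@]2(CO2)C/C(C)=C/[C@@H](C)C1 | intermediate
36 | (3R,5R,7E,9S,12E,14S)-14-ethyl-3,7,9,13-tetramethyl-11-methylidenespiro[oxacyclotetradeca-7,12-diene-5,2'-oxirane]-2,4-dione | C=C1/C=C(\C)[C@H](CC)OC(=O)[C@H](C)C(=O)[C@]2(CO2)C/C(C)=C/[C@@H](C)C1 | intermediate
37 | (3R,5R,7E,9S,12E,14S)-14-ethyl-5-hydroxy-5-(hydroxymethyl)-3,7,9,13-tetramethyl-11-methylideneoxacyclotetradeca-7,12-diene-2,4-dione | C=C1/C=C(\C)[C@H](CC)OC(=O)[C@H](C)C(=O)[C@](O)(CO)C/C(C)=C/[C@@H](C)C1 | target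

## Step count and risks

Total step count: 24.
Longest linear sequence: 14 steps (steps 5–11, then 18–24), which is 58 % of the total. The other two branches are 13 steps each (1–4, 10, 11, 18–24 and 12–24).

The three steps most likely to fail:

**Step 24, hydrolysis of the spiro-epoxy ketone.** The oxirane CH2 is neopentyl-like, and the product can ring-contract (the C4 hydroxyl or the new CH2OH attacking the lactone carbonyl) if acid treatment is prolonged. The fallback sets out from epoxy alcohol 35 and comes back to the route at 37. Ti(OiPr)4-assisted opening of 35 with chloroacetic acid, in which the titanium alkoxide of the C3 hydroxyl delivers the carboxylate to the distal CH2 so that C4 is untouched, gives the chloroacetate diol F1. Dess–Martin oxidation of its secondary hydroxyl gives the keto chloroacetate F2. Thiourea with NaHCO3 in ethanol at 40 °C then removes the chloroacetyl group under almost neutral conditions and gives 37.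

**Step 22, epoxidation on the macrocycle.** The ring may not let the carbinol adopt the geometry the titanium–tartrate catalyst needs, giving slow reaction or low diastereoselectivity. The fallback sets out from the open-chain imide 29 and comes back at 35, moving the epoxidation in front of the ring closure. Acetylation of the C13 hydroxyl (Ac2O, pyridine, DMAP) gives the acetate F3, and HF·pyridine frees the C3 hydroxyl to give the allylic alcohol F4. The same L-(+)-tartrate epoxidation, now on a flexible chain with only one free allylic alcohol, gives the epoxy alcohol F5. LiOH/H2O2 removes the auxiliary and the acetate to give the epoxy dihydroxy acid F6, which is kept cold and used at once because 4,5-epoxy acids lactonise. Shiina macrolactonisation at the C13 hydroxyl (the hindered C3 hydroxyl could only form a β-lactone) gives 35.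

**Step 18, Stille union.** The tin-bearing carbon of 18 carries a methyl group, which slows transmetalation, and the allyl–palladium intermediate may lose a β-hydrogen instead. The fallback sets out from 28 and 18 and comes back at 33, swapping the roles of fragment union and ring closure. LiOH/H2O2 on 28 gives the acid F7. Esterification of F7 with the C13 hydroxyl of 18 (2-methyl-6-nitrobenzoic anhydride, DMAP) gives the ester F8, which carries both the alkenylstannane and the allylic chloride. Intramolecular allyl–vinyl Stille coupling at high dilution (Pd2(dba)3, P(2-furyl)3, NMP) then closes the 14-membered ring at C5–C6 and gives 33 directly.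

## Further compounds

F1 | step 24 | [(3R,4S,5R,7E,9S,12E,14S)-14-ethyl-4,5-dihydroxy-3,7,9,13-tetramethyl-11-methylidene-2-oxooxacyclotetradeca-7,12-dien-5-yl]methyl 2-chloroacetate | C=C1/C=C(\C)[C@H](CC)OC(=O)[C@H](C)[C@H](O)[C@](O)(COC(=O)CCl)C/C(C)=C/[C@@H](C)C1
F2 | step 24 | [(3R,5R,7E,9S,12E,14S)-14-ethyl-5-hydroxy-3,7,9,13-tetramethyl-11-methylidene-2,4-dioxooxacyclotetradeca-7,12-dien-5-yl]methyl 2-chloroacetate | C=C1/C=C(\C)[C@H](CC)OC(=O)[C@H](C)C(=O)[C@](O)(COC(=O)CCl)C/C(C)=C/[C@@H](C)C1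
F3 | step 22 | 13-O-acetate of 29 | CC[C@H](OC(C)=O)/C(C)=C/C(=C)C[C@H](C)/C=C(\C)CC(=C)[C@@H](O[Si](CC)(CC)CC)[C@@H](C)C(=O)N1[C@@H](Cc2ccccc2)COC1=O
F4 | step 22 | 13-O-acetyl-3-hydroxy imide (F3 without the triethylsilyl group) | CC[C@H](OC(C)=O)/C(C)=C/C(=C)C[C@H](C)/C=C(\C)CC(=C)[C@@H](O)[C@@H](C)C(=O)N1[C@@H](Cc2ccccc2)COC1=O
F5 | step 22 | (4R)-4,4-epoxymethano derivative of F4 (oxirane on C4 and its former methylidene carbon; 2R,3S) | CC[C@H](OC(C)=O)/C(C)=C/C(=C)C[C@H](C)/C=C(\C)C[C@@]3(CO3)[C@@H](O)[C@@H](C)C(=O)N1[C@@H](Cc2ccccc2)COC1=O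
F6 | step 22 | (2R,3S)-3-hydroxy-3-{(2R)-2-[(2E,4S,7E,9S)-9-hydroxy-2,4,8-trimethyl-6-methylideneundeca-2,7-dien-1-yl]oxiran-2-yl}-2-methylpropanoic acid | CC[C@H](O)/C(C)=C/C(=C)C[C@H](C)/C=C(\C)C[C@@]1(CO1)[C@@H](O)[C@@H](C)C(=O)O
F7 | step 18 | (2R,3S)-4-(chloromethyl)-2-methyl-3-(triethylsilyloxy)pent-4-enoic acid | C=C(CCl)[C@@H](O[Si](CC)(CC)CC)[C@@H](C)C(=O)O
F8 | step 18 | (3S,4E,8S,9E)-4,8-dimethyl-6-methylidene-10-(tributylstannyl)undeca-4,9-dien-3-yl (2R,3S)-4-(chloromethyl)-2-methyl-3-(triethylsilyloxy)pent-4-enoate | CCCC[Sn](CCCC)(CCCC)/C(C)=C/[C@@H](C)CC(=C)/C=C(\C)[C@H](CC)OC(=O)[C@H](C)[C@H](O[Si](CC)(CC)CC)C(=C)CCl
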